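Ring C is opened at the C3–C4 bond. The ketone carbon C4 sits on ring A beside the carbon that bears O1, and the unit O1–C2(aryl)–C3 is an enol ether in disguise, so the flavanone is an isomer of a ring A salicylaldehyde whose phenol oxygen carries a 1-(2,6-dimethoxyphenyl)vinyl group. A cationic rhodium–bisphosphine catalyst is asked to add the formyl C–H bond across that vinyl ether, which in one operation forms C3–C4 and C2–H, closes ring C and sets C2 as S. The aldehyde is reached by methylenation of an aryl 2,6-dimethoxybenzoate with the formyl group parked as a silyl-protected carbinol; a final chelation-controlled O-demethylation frees the 5-hydroxyl.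

Key step: step 9

Assumption: DTBM-SEGPHOS is used as whichever antipode leads to 2S; the sense of induction on an oxygen-tethered enol ether has to be established in a first run, and both antipodes of the ligand are equally available.

Step 1
Reactants: 1 1,2,3,5-tetramethoxybenzene
Product: 3 2,3,4,6-tetramethoxybenzaldehyde, via iminium chloride 2 (not isolated)
Conditions: POCl3 (1.5 equiv), DMF, 0 → 60 °C; then H2O
Reagents that add atoms: N,N-dimethylformamide CN(C)C=O; water O
Why: Vilsmeier–Haack formylation, in which the two free ring positions of 1 are equivalent by symmetry and each lies ortho to two and para to one methoxy group, so a single aldehyde should form after hydrolysis of the iminium salt.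

Step 2
Reactants: 3 2,3,4,6-tetramethoxybenzaldehyde
Product: 5 2-hydroxy-3,4,6-trimethoxybenzaldehyde, via dichloroboron phenoxide 4 (not isolated)
Conditions: BCl3 (1.1 equiv), CH2Cl2, −78 → 0 °C; then H2O
Reagents that add atoms: none
Why: Chelation-directed Lewis acid ether cleavage, in which BCl3 held on the formyl oxygen cleaves an ortho methyl ether through a six-membered boron chelate; of the two ortho ethers the one at C2, twisted out of the ring plane by the 3-methoxy group and therefore more basic and more exposed, is the one expected to react, and one equivalent of reagent stops a second cleavage.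

Step 3
Reactants: 5 2-hydroxy-3,4,6-trimethoxybenzaldehyde; 6 2,6-dimethoxybenzoyl chloride
Product: 7 2-formyl-3,5,6-trimethoxyphenyl 2,6-dimethoxybenzoate
Conditions: pyridine, DMAP (cat.), 0 → 60 °C
Reagents that add atoms: none
Why: Acylation of a phenol by an acid chloride under nucleophilic catalysis, a standard way to esterify ortho-carbonyl phenols with this acid chloride; esterifying before any reduction means that a free, electron-rich 2-hydroxybenzyl alcohol prone to ortho-quinone methide formation is never handled.

Step 4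
Reactants: 7 2-formyl-3,5,6-trimethoxyphenyl 2,6-dimethoxybenzoate
Product: 8 2-(hydroxymethyl)-3,5,6-trimethoxyphenyl 2,6-dimethoxybenzoate
Conditions: NaBH4, THF–MeOH, −10 °C; pH 7 buffer
Reagents that add atoms: none
Why: Chemoselective borohydride reduction of an aldehyde beside an ester, in which the 2,6-dimethoxybenzoate carbonyl is shielded on both faces by its ortho substituents, so neither ester reduction nor acyl transfer to the new carbinol should compete at low temperature.

Step 5
Reactants: 8 2-(hydroxymethyl)-3,5,6-trimethoxyphenyl 2,6-dimethoxybenzoate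
Product: 9 2-({[tert-butyl(dimethyl)silyl]oxy}methyl)-3,5,6-trimethoxyphenyl 2,6-dimethoxybenzoate
Conditions: TBSCl, imidazole, DMF, rt
Reagents that add atoms: tert-butyldimethylsilyl chloride CC(C)(C)[Si](C)(C)Cl
Why: Standard silylation of a primary alcohol with a silyl chloride and imidazole, needed because a free hydroxyl would quench the titanium carbene of the next step and an aldehyde would be methylenated by it.

Step 6
Reactants: 9 2-({[tert-butyl(dimethyl)silyl]oxy}methyl)-3,5,6-trimethoxyphenyl 2,6-dimethoxybenzoate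
Product: 10 tert-butyl[(2-{[1-(2,6-dimethoxyphenyl)ethenyl]oxy}-3,4,6-trimethoxyphenyl)methoxy]dimethylsilane
Conditions: (C5H5)2Ti(CH3)2 (3 equiv), toluene–THF, 70 °C, dark; Et3N-deactivated silica
Reagents that add atoms: dimethyltitanocene (C5H5)2Ti(CH3)2 C[Ti](C)(C1C=CC=C1)C1C=CC=C1
Why: Petasis methylenation of an aryl ester, a carbonyl olefination by titanocene methylidene through an oxatitanacyclobutane that is established for turning aryl benzoates into 1-arylvinyl aryl ethers; the reagent is neither acidic nor basic, so the silyl ether, the methyl ethers and the acid-labile product should survive.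

Step 7
Reactants: 10 tert-butyl[(2-{[1-(2,6-dimethoxyphenyl)ethenyl]oxy}-3,4,6-trimethoxyphenyl)methoxy]dimethylsilane
Product: 11 (2-{[1-(2,6-dimethoxyphenyl)ethenyl]oxy}-3,4,6-trimethoxyphenyl)methanol
Conditions: Bu4NF, THF, 0 °C → rt
Reagents that add atoms: none
Why: Fluoride-mediated cleavage of a silyl ether, run in a basic medium that leaves the aryl vinyl ether and the easily ionised benzylic alcohol untouched.

Step 8
Reactants: 11 (2-{[1-(2,6-dimethoxyphenyl)ethenyl]oxy}-3,4,6-trimethoxyphenyl)methanol
Product: 12 2-{[1-(2,6-dimethoxyphenyl)ethenyl]oxy}-3,4,6-trimethoxybenzaldehyde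
Conditions: MnO2 (activated, excess), CH2Cl2, rt
Reagents that add atoms: none
Why: Heterogeneous MnO2 oxidation of a benzylic alcohol, which stops at the aldehyde and runs without acid, so the enol ether should not be hydrolysed.

Step 9
Reactants: 12 2-{[1-(2,6-dimethoxyphenyl)ethenyl]oxy}-3,4,6-trimethoxybenzaldehyde
Product: 13 (2S)-2-(2,6-dimethoxyphenyl)-5,7,8-trimethoxy-2,3-dihydro-4H-chromen-4-one
Conditions: [Rh(cod)Cl]2 (2.5 mol %), DTBM-SEGPHOS (5.5 mol %, single enantiomer that gives the 2S product), Na[B(C6H3(CF3)2)4] (5 mol %), 1,4-dioxane, 80 °C, argon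
Reagents that add atoms: none
Why: Proposed new method: the chloride-free cationic complex of monovalent rhodium with the bisphosphine should insert into the formyl C–H bond of 12 to give an acyl hydride of trivalent rhodium held next to the enol ether through O1, the hydride then migrates to C2 while the metal takes the terminal carbon C3, and C–C reductive elimination from the resulting seven-membered acyl(alkyl)rhodacycle makes the C3–C4 bond and returns the catalyst. The closest known reaction type is the rhodium-catalysed endo- and enantioselective intramolecular hydroacylation of 1,1-disubstituted alkenes in ortho-allylbenzaldehydes, which gives 3-substituted tetralones; 12 differs in having oxygen in place of the benzylic CH2 and a bulky, electron-rich aryl group on the alkene, and that change is untested. Ring C closes in a formal 6-endo-trig mode, both alkene carbons becoming ring members. The single new stereocentre C2 is created in the insertion that forms the C2–H bond (or, should that insertion be reversible, in the reductive elimination of the faster diastereomeric rhodacycle), and the enol ether face that receives hydride is dictated by the axially chiral bisphosphine, which is pure catalyst control because the substrate has no stereocentre. The step needs endo over exo regiochemistry and C–C bond formation over decarbonylation: the exo path would demand a tertiary, oxygen-bearing alkyl–rhodium bond at C2 and a benzofuran-3-one with a quaternary carbon, which the 1,1-disubstitution and the O1 polarisation of the alkene disfavour, while an acyl group flanked by two ortho oxygens should be slow to extrude CO. The second ortho oxygen is kept as a methyl ether and not as a free phenol, which would hold the acyl rhodium in a salicylaldehyde-type chelate on the side away from the alkene, and the neutral medium leaves the product configurationally stable.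

Step 10
Reactants: 13 (2S)-2-(2,6-dimethoxyphenyl)-5,7,8-trimethoxy-2,3-dihydro-4H-chromen-4-one
Product: 15 (2S)-2-(2,6-dimethoxyphenyl)-5-hydroxy-7,8-dimethoxy-2,3-dihydro-4H-chromen-4-one, via dichloroboron chelate 14 (not isolated)
Conditions: BCl3 (1.2 equiv), CH2Cl2, −78 → −20 °C; then H2O
Reagents that add atoms: none
Why: Chelation-directed Lewis acid cleavage of the methyl ether peri to the C4 ketone, the standard way to unmask a 5-hydroxyl in flavanones, in which BCl3 bound to O4 reaches only the 5-O-methyl group, the other four ethers have no carbonyl partner, and the low temperature is chosen so that the C2–O1 bond is not ionised and the 2S centre is kept.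

Compound list
1 | 1,2,3,5-tetramethoxybenzene | COc1cc(OC)c(OC)c(OC)c1 | starting material
2 | N,N-dimethyl-1-(2,3,4,6-tetramethoxyphenyl)methaniminium chloride (not isolated) | C[N+](C)=Cc1c(OC)cc(OC)c(OC)c1OC.[Cl-] | intermediate
3 | 2,3,4,6-tetramethoxybenzaldehyde | O=Cc1c(OC)cc(OC)c(OC)c1OC | intermediate
4 | 2-[(dichloroboranyl)oxy]-3,4,6-trimethoxybenzaldehyde, boron chelated by the formyl oxygen (not isolated) | O=Cc1c(OC)cc(OC)c(OC)c1OB(Cl)Cl | intermediate
5 | 2-hydroxy-3,4,6-trimethoxybenzaldehyde | O=Cc1c(OC)cc(OC)c(OC)c1O | intermediate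
6 | 2,6-dimethoxybenzoyl chloride | COc1cccc(OC)c1C(=O)Cl | starting material
7 | 2-formyl-3,5,6-trimethoxyphenyl 2,6-dimethoxybenzoate | O=Cc1c(OC)cc(OC)c(OC)c1OC(=O)c1c(OC)cccc1OC | intermediate
8 | 2-(hydroxymethyl)-3,5,6-trimethoxyphenyl 2,6-dimethoxybenzoate | OCc1c(OC)cc(OC)c(OC)c1OC(=O)c1c(OC)cccc1OC | intermediate
9 | 2-({[tert-butyl(dimethyl)silyl]oxy}methyl)-3,5,6-trimethoxyphenyl 2,6-dimethoxybenzoate | CC(C)(C)[Si](C)(C)OCc1c(OC)cc(OC)c(OC)c1OC(=O)c1c(OC)cccc1OC | intermediate
10 | tert-butyl[(2-{[1-(2,6-dimethoxyphenyl)ethenyl]oxy}-3,4,6-trimethoxyphenyl)methoxy]dimethylsilane | C=C(Oc1c(OC)c(OC)cc(OC)c1CO[Si](C)(C)C(C)(C)C)c1c(OC)cccc1OC | intermediate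
11 | (2-{[1-(2,6-dimethoxyphenyl)ethenyl]oxy}-3,4,6-trimethoxyphenyl)methanol | C=C(Oc1c(OC)c(OC)cc(OC)c1CO)c1c(OC)cccc1OC | intermediate
12 | 2-{[1-(2,6-dimethoxyphenyl)ethenyl]oxy}-3,4,6-trimethoxybenzaldehyde | C=C(Oc1c(OC)c(OC)cc(OC)c1C=O)c1c(OC)cccc1OC | intermediate
13 | (2S)-2-(2,6-dimethoxyphenyl)-5,7,8-trimethoxy-2,3-dihydro-4H-chromen-4-one, the (2S)-5,7,8,2',6'-pentamethoxyflavanone | COc1cc(OC)c2c(c1OC)O[C@H](c1c(OC)cccc1OC)CC2=O | intermediate
14 | (2S)-5-[(dichloroboranyl)oxy]-2-(2,6-dimethoxyphenyl)-7,8-dimethoxy-2,3-dihydro-4H-chromen-4-one, boron chelated by O4 (not isolated) | COc1cc(OB(Cl)Cl)c2c(c1OC)O[C@H](c1c(OC)cccc1OC)CC2=O | intermediate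
15 | (2S)-2-(2,6-dimethoxyphenyl)-5-hydroxy-7,8-dimethoxy-2,3-dihydro-4H-chromen-4-one, the (2S)-5-hydroxy-7,8,2',6'-tetramethoxyflavanone | COc1cc(O)c2c(c1OC)O[C@H](c1c(OC)cccc1OC)CC2=O | target

Total step count: 10
Longest linear sequence: 10 steps (1 to 15)

Steps most likely to fail

Step 9. The hindered, electron-rich enol ether may fail to insert into the rhodium hydride, so that the acyl hydride decarbonylates instead. The cationic metal may also act as a Lewis acid and trigger a carbonyl–ene type closure or hydrolysis of the vinyl ether. Facial selectivity may be poor with a 2,6-disubstituted aryl group on the alkene. The fallback uses known chemistry, sets out from 1 and comes back at 13. Friedel–Crafts acetylation of 1 (acetyl chloride, AlCl3, CH2Cl2), which also cleaves the hindered ortho ether through the aluminium chelate, should give 1-(2-hydroxy-3,4,6-trimethoxyphenyl)ethan-1-one F1. Claisen–Schmidt condensation with 2,6-dimethoxybenzaldehyde (COc1cccc(OC)c1C=O; KOH, EtOH) gives (2E)-3-(2,6-dimethoxyphenyl)-1-(2-hydroxy-3,4,6-trimethoxyphenyl)prop-2-en-1-one F2. Oxa-Michael closure (NaOAc, EtOH, reflux) gives racemic 2-(2,6-dimethoxyphenyl)-5,7,8-trimethoxy-2,3-dihydro-4H-chromen-4-one F3. Kinetic resolution by asymmetric transfer hydrogenation (RuCl(p-cymene)[(R,R)-TsDPEN], HCO2H–Et3N, stopped near half conversion) is expected to reduce the 2R ketone to the cis alcohol (2R,4R)-2-(2,6-dimethoxyphenyl)-5,7,8-trimethoxy-3,4-dihydro-2H-chromen-4-ol F4 and to leave 13, which is separated by chromatography. At most half of the racemate can be recovered this way.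

Step 6. The addition of titanocene methylidene to an ester carbonyl that is shielded on both faces by ortho methoxy groups, and attached to a doubly ortho-substituted aryl oxygen, may be too slow, so that the reagent decays before the ester is consumed. The product may also be lost by hydrolysis during isolation. The fallback forms the O1–C2 bond instead of the C2=C3 bond; it sets out from 5 and comes back at 12, bypassing steps 3 to 8. 1-(2,6-Dimethoxyphenyl)ethan-1-one (CC(=O)c1c(OC)cccc1OC) is converted with KN(SiMe3)2 and PhNTf2 (THF, −78 °C) into 1-(2,6-dimethoxyphenyl)ethenyl trifluoromethanesulfonate F5. Palladium-catalysed C–O coupling of F5 with phenol 5 (Pd2(dba)3, 2-(di-tert-butylphosphino)biphenyl, K3PO4, toluene, 90 °C), an established route from enol triflates and phenols to aryl enol ethers, should then give 12 directly. It is kept as a reserve because the phenol is hindered and chelating.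

Step 10. The boron Lewis acid on O4 may promote ionisation of the C2–O1 bond, which is benzylic to an aryl group with two ortho methoxy donors. Ring C would then open and reclose with erosion of enantiopurity. The fallback changes the protecting group so that the last step is a neutral hydrogenolysis; it sets out from 7 and comes back at 15.
- BCl3 (1.05 equiv, CH2Cl2, −78 °C) cleaves the one methyl ether chelated to the aldehyde of 7 and gives 2-formyl-3-hydroxy-5,6-dimethoxyphenyl 2,6-dimethoxybenzoate F6.
- Benzyl bromide and K2CO3 in DMF give 3-(benzyloxy)-2-formyl-5,6-dimethoxyphenyl 2,6-dimethoxybenzoate F7.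
- The conditions of steps 4 to 8 then give in turn:
  - 3-(benzyloxy)-2-(hydroxymethyl)-5,6-dimethoxyphenyl 2,6-dimethoxybenzoate F8;
  - 3-(benzyloxy)-2-({[tert-butyl(dimethyl)silyl]oxy}methyl)-5,6-dimethoxyphenyl 2,6-dimethoxybenzoate F9;
  - {[6-(benzyloxy)-2-{[1-(2,6-dimethoxyphenyl)ethenyl]oxy}-3,4-dimethoxyphenyl]methoxy}(tert-butyl)dimethylsilane F10;
  - [6-(benzyloxy)-2-{[1-(2,6-dimethoxyphenyl)ethenyl]oxy}-3,4-dimethoxyphenyl]methanol F11;
  - 6-(benzyloxy)-2-{[1-(2,6-dimethoxyphenyl)ethenyl]oxy}-3,4-dimethoxybenzaldehyde F12.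
- The hydroacylation of step 9 applied to F12 gives (2S)-5-(benzyloxy)-2-(2,6-dimethoxyphenyl)-7,8-dimethoxy-2,3-dihydro-4H-chromen-4-one F13.
- Hydrogenolysis (H2, Pd on carbon, EtOAc, rt) releases 15 without any Lewis acid.

Further compounds
F1 | step 9 | 1-(2-hydroxy-3,4,6-trimethoxyphenyl)ethan-1-one | CC(=O)c1c(O)c(OC)c(OC)cc1OC
F2 | step 9 | (2E)-3-(2,6-dimethoxyphenyl)-1-(2-hydroxy-3,4,6-trimethoxyphenyl)prop-2-en-1-one | COc1cccc(OC)c1/C=C/C(=O)c1c(O)c(OC)c(OC)cc1OC
F3 | step 9 | racemic 2-(2,6-dimethoxyphenyl)-5,7,8-trimethoxy-2,3-dihydro-4H-chromen-4-one | COc1cc(OC)c2c(c1OC)OC(c1c(OC)cccc1OC)CC2=O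
F4 | step 9 | (2R,4R)-2-(2,6-dimethoxyphenyl)-5,7,8-trimethoxy-3,4-dihydro-2H-chromen-4-ol | COc1cc(OC)c2c(c1OC)O[C@@H](c1c(OC)cccc1OC)C[C@H]2O
F5 | step 6 | 1-(2,6-dimethoxyphenyl)ethenyl trifluoromethanesulfonate | C=C(OS(=O)(=O)C(F)(F)F)c1c(OC)cccc1OC
F6 | step 10 | 2-formyl-3-hydroxy-5,6-dimethoxyphenyl 2,6-dimethoxybenzoate | O=Cc1c(O)cc(OC)c(OC)c1OC(=O)c1c(OC)cccc1OC
F7 | step 10 | 3-(benzyloxy)-2-formyl-5,6-dimethoxyphenyl 2,6-dimethoxybenzoate | O=Cc1c(OCc2ccccc2)cc(OC)c(OC)c1OC(=O)c1c(OC)cccc1OC
F8 | step 10 | 3-(benzyloxy)-2-(hydroxymethyl)-5,6-dimethoxyphenyl 2,6-dimethoxybenzoate | OCc1c(OCc2ccccc2)cc(OC)c(OC)c1OC(=O)c1c(OC)cccc1OC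
F9 | step 10 | 3-(benzyloxy)-2-({[tert-butyl(dimethyl)silyl]oxy}methyl)-5,6-dimethoxyphenyl 2,6-dimethoxybenzoate | CC(C)(C)[Si](C)(C)OCc1c(OCc2ccccc2)cc(OC)c(OC)c1OC(=O)c1c(OC)cccc1OC
F10 | step 10 | {[6-(benzyloxy)-2-{[1-(2,6-dimethoxyphenyl)ethenyl]oxy}-3,4-dimethoxyphenyl]methoxy}(tert-butyl)dimethylsilane | C=C(Oc1c(OC)c(OC)cc(OCc2ccccc2)c1CO[Si](C)(C)C(C)(C)C)c1c(OC)cccc1OC
F11 | step 10 | [6-(benzyloxy)-2-{[1-(2,6-dimethoxyphenyl)ethenyl]oxy}-3,4-dimethoxyphenyl]methanol | C=C(Oc1c(OC)c(OC)cc(OCc2ccccc2)c1CO)c1c(OC)cccc1OC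
F12 | step 10 | 6-(benzyloxy)-2-{[1-(2,6-dimethoxyphenyl)ethenyl]oxy}-3,4-dimethoxybenzaldehyde | C=C(Oc1c(OC)c(OC)cc(OCc2ccccc2)c1C=O)c1c(OC)cccc1OC
F13 | step 10 | (2S)-5-(benzyloxy)-2-(2,6-dimethoxyphenyl)-7,8-dimethoxy-2,3-dihydro-4H-chromen-4-one | COc1cc(OCc2ccccc2)c2c(c1OC)O[C@H](c1c(OC)cccc1OC)CC2=O
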